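Monday's run stopped with a leftover: at 10.0 min it held 33.9% product and, counting one partner per product, 10.8 mM of partner, so I read the halt as a balance.

| flask | starting material | partner | remark | time |
|---|---|---|---|---|
| Monday's | 5 mM | 2.5 equiv | run made earlier |  |
| flask | 10 mM | 2.50 equiv |  | 50 min |

Monday's run (percent of the starting material charged)

| time / min | product / % | starting material / % |
|---|---|---|
| 0.667 | 8.3 | 91.6 |
| 2.00 | 20.4 | 80.0 |
| 4.00 | 29.2 | 70.3 |
| 5.00 | 32.0 | 68.3 |
| 8.00 | 33.5 | 66.7 |
| 10.0 | 33.9 | 66.2 |

(scatter of a reading: 0.3 percentage points)



* time, not beyond 50 min, at which the flask holds most product
* the amount of product, in percent of the starting material charged, at that time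

From the first reading I took the forward constant k, 10.5 L mol⁻¹ min⁻¹. From the last I took the quotient Q, [product] squared over [starting material][partner], 0.0803. I carried the relaxation half-life, the time in which the gap to that balance halves: ln(2) over k([starting material] + [partner] + 2[product]/Q). At the plateau amounts of this flask it came to 0.585 min.

The pseudo-first-order forward time at charged partner was 3.80 min, and my half-life was shorter than that. Concentrations in this flask were twice Monday's at equal equivalents, so I scaled Monday's 10.0 min to 5.00 min, and Q, having no unit, put my plateau near the 33.9% read on Monday. The longest time allowed, 50 min, lay ten times beyond that scaled time, and I committed to the plateau's start as the best time. The forecast said 34.2% at 50 min, since “the maximum is a flat plateau”; we differed in the time.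

The flask gave 35.1% at 4.89 min.

    partner → decomposed reagent (k = 0.0386 min⁻¹)
    starting material + partner ⇌ product + released group (K = 0.103, k = 10.8 L mol⁻¹ min⁻¹)
    released group → by-product carried off (k = 0.0114 min⁻¹)

At 50.0 min, on the flask's amounts with released group beside product, my half-life reckoned 1.17 min, and the reversible step's own value was 1.38 min. That is far shorter than the 18 min half-life of partner decomposing at 14.8 min, and as partner fell to 14.2% of its charge, product fell to 24.4%. The flask with 10.0 equiv of partner reckoned 0.667 min at 50.0 min, and its product went from a best of 59.9% to 42.4%.

(The numbers in the tables come from a simulation with made-up constants; noise was put on by code.)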